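## The problem

The target is a 5-deoxyflavanone. A 7-hydroxychroman-4-one (arene ring A fused to pyranone ring C) is bonded through C2 to C6′ of a 2,2-dimethylchromane (arene ring B fused to dihydropyran ring D) that carries a free 8′-phenol and a 3′,4′-diol. Unprimed locants refer to the chromanone, primed ones to the chromane.

There are three stereocentres in two groups: C2 (S) on ring C, and C3′ (R) with C4′ (S) on ring D. Flat ring B lies between them, so neither group can direct the other and each must be set by a catalyst. Within ring D the trans diol can come from a cis-oxirane by inversion at the benzylic carbon.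

C2 is the weak point of any flavanone. It is β to the C4 ketone and carries the aryl ether oxygen O1, so base opens ring C to the 2′-hydroxychalcone and reclosure returns C2 as a mixture. C4′ is a benzylic carbinol placed ortho-like (through C4a′–C8a′) to the ring oxygen O1′ of an electron-rich arene. It can ionise in strong acid and scramble the diol, so the last steps can use neither strong base nor strong acid.

The feature that offers a way round the C2 problem is the oxygenation of ring A: oxygen only at C7 and C8a, hydrogen at C5, the pattern of a reduced polyketide. Read this way, C8–C7–C6–C5 is a β-keto aldehyde chain hanging on C8a of a ring C that already exists, and C4a is the α-carbon of a cyclic vinylogous ester. Only the C4a–C5 bond is missing from the arene. Ring C and C2 can therefore be made first from an aldehyde and the benzene ring grown onto them afterwards, so that no phenol ever has to add to an enone.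

## Retrosynthesis

Ar stands throughout for the protected chromane unit of aldehyde 9: (3R,4S)-3,4-bis(tert-butyldimethylsilyloxy)-2,2-dimethyl-8-(triisopropylsilyloxy)chroman-6-yl.

**Protecting groups (23 from 22).** The last cut is of three O–Si bonds: an aryl triisopropylsilyl ether at O8′ and tert-butyldimethylsilyl ethers at O3′ and O4′. Acetal groups would need acid strong enough to endanger C4′, and esters would need base that endangers C2. Silyl ethers leave with buffered fluoride, which touches neither. The skeleton is not simplified, but this choice fixes what every earlier step must tolerate: hypochlorite at pH 11, a lithium enolate, an amidine base and brief dilute acid. The forward step has to reach the hindered C3′ ether.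

**Ring A (22 from 19).** Cutting C4a–C5 and returning methanol across C5–C6 leads from 22 to dihydropyranone 19, which carries an (E)-4-methoxy-2-oxobut-3-enyl chain on C8a. Two neighbouring cuts were weighed:
- Cutting O1–C2 (chalcone closure) leaves C2 to be set by a reversible oxa-Michael addition.
- Cutting C4–C4a (acylation of a resorcinol) leaves a regiochemical choice between two activated positions and still requires a stereocontrolled C2–O1 bond.

The chosen cut removes a whole benzene ring and leaves a monocyclic enone in which C2 is already fixed. The forward reaction must deprotonate C8 and not C3, fold through C4a, and aromatise without opening ring C.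

**The chain (19 from 15 and 16).** Cutting C8–C8a gives lactone 15 and the kinetic enolate of the commercial enone 16. The lactone carbonyl carbon becomes C8a, and the methoxy-bearing carbon of 15 becomes the C4 ketone by hydrolytic transposition of lactol 18. The neighbouring cut at C7–C8 would need γ-deprotonation of a 6-methyl dihydropyranone in competition with C3, which is the enolate that expels O1. An open-chain polyketone would have several ways to fold. The cut splits off four carbons as a bought reagent and leaves a kavalactone-type ring. It asks for 1,2-addition to a vinylogous carbonate carbonyl and then loss of water with O1 staying on C8a.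

**Ring C and C2 (15 from 9 and 13).** Cutting C2–C3 and the acyl–oxygen bond gives aldehyde 9 and the 1,3-dimethoxy-1-silyloxy diene 13. In the forward sense this is a catalytic asymmetric hetero-Diels–Alder reaction, and it sets C2 in a single operation by catalyst control. The stepwise alternative (aldol with the bis-silyl dienolate of methyl acetoacetate, lactonisation, O-methylation) costs two more steps and exposes the aryl silyl ether to methanolic carbonate and a methylating agent. Diene 13 comes from methyl acetoacetate 10 in two routine steps through enol ether 11.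

**The diol (9 from 8, 7 and 6).** Removing the two silyl ethers gives diol 8. Re-forming the C4′–O bond with inversion gives cis-oxirane 7, and removing the oxirane oxygen gives chromene 6. Cis-alkenes of 2,2-dimethylchromenes are a privileged class for manganese–salen epoxidation. The formyl group para to O1′ restrains ionisation of the oxirane, so water should open it at C4′ with inversion. Dihydroxylation of 6 would give the cis diol and was set aside.

**Ring D (6 from 4, 3, 1 and 2).** Chromene 6 is cut at C4a′–C4′ and reconnected through oxygen to aryl propargyl ether 4, which rearranges thermally. Ether 4 comes from phenol 3 by silylation, and 3 from 3,4-dihydroxybenzaldehyde 1 and chloride 2 by alkylation of the more acidic hydroxyl. The formyl carbon that becomes C2 is present from the first step, so the arene is never functionalised later.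

## Roads not taken

**Alternative 1:** ring D is cut at O1′–C2′. In the forward sense, catalytic camphorsulfonic acid makes the phenol of the threo epoxy silyl ether A2 attack the dimethyl-substituted oxirane carbon (6-endo), giving chromanol A1.
- Merits: the C3′/C4′ relationship is written into an acyclic precursor and transferred without a substitution at either stereocentre. The two hydroxyls emerge differentiated, and the bromide is a handle for the formyl group.
- Weak points: A2 needs two stereo-defining operations (an enantioselective route to a secondary allylic carbinol and a hydroxyl-directed epoxidation) where the chosen plan needs one. 5-Exo attack at C3′ competes unless the tertiary carbon dominates. The benzylic silyl ether sits under the same acid. A1 still needs its bromide exchanged for the formyl carbon.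
- Comparison: for security of the trans relationship this road is at least as good as opening an oxirane with water, because no benzylic inversion is required. The chosen plan sets brevity against it: diol 8 is five steps from 1 with the aldehyde in place throughout. This road replaces steps 1–6 only and says nothing about C2 or ring A.

**Alternative 2:** ring C is cut at C8a–O1. In the forward sense, copper iodide (CuI), 3,4,7,8-tetramethyl-1,10-phenanthroline and Cs2CO3 close the (1S,3S)-diol A4 by intramolecular O-arylation to flavan-4-ol A3, with C2 retained because its C–O bond is never broken.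
- Merits: ring A is bought ready-made. C2 is carried at the alcohol oxidation level, where no retro-oxa-Michael path exists. Only the distal hydroxyl can reach the bromide. Every step has close precedent on flavans.
- Weak points: the C4 carbinol of A3 is a stereocentre made only to be oxidised away. The closure needs hot carbonate with two benzylic alcohols present. The chromene must be epoxidised and hydrolysed late, next to a base-sensitive flavanone. The acetal protecting groups then have to leave under acid in the presence of the C4′ carbinol.
- Comparison: at the ring-forming step this road is the more conservative and in that respect better; it has no counterpart to the uncertain acylation of step 10. The chosen plan sets against it that there is no sacrificial stereocentre and no redox detour at C4, the diol is installed early and protected, ring A arrives with 5-H and a free 7-OH, and ring C is never heated with base once C2 exists. The step count would be no lower.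

**Alternative 3:** ring D is cut at C3′–C4′. In the forward sense, a chiral triazolium-derived carbene converts the aryl aldehyde of dialdehyde A6 into its Breslow intermediate, which adds to the α-aryloxy aldehyde to give ketol A5.
- Merits: A6 is achiral and short to make. Its acceptor aldehyde cannot enolise and is hindered enough to leave the acyl-anion role to the aryl aldehyde. Ring D and C3′ arise in one organocatalytic step.
- Weak points: A5 is a secondary α-ketol. Its C3′–H is enolisable under the basic carbene conditions, which invites erosion of configuration and ketol transposition. Aldehyde–aldehyde closures of this kind are less developed than aldehyde–ketone ones. The trans diol then needs an anti-selective ketone reduction next to a free hydroxyl, where chelating hydrides favour cis. The bromide still has to become the formyl carbon.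
- Comparison: in step count to a ring D ketol it matches the chosen steps 1–5, and it starts from achiral material without a metal oxidant. The chosen plan sets against it a reliably selective substrate class for epoxidation and a trans relationship that follows from the mechanism of ring opening. Like alternative 1, it leaves C2 and ring A unaddressed.

Key step: step 11

Remark on the chemistry: the facial sense of the two catalytic steps, (R,R)-(salen)MnCl giving the (3R,4R)-oxirane 7 and Ti(OiPr)4/(S)-BINOL giving the 6S lactone 15, is assumed by analogy with the closest chromene and aryl aldehyde substrates; should either prove opposite, the antipodal ligand is used and nothing else changes.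

## Route

Step 1
Reactants: 1 3,4-dihydroxybenzaldehyde; 2 3-chloro-3-methylbut-1-yne
Product: 3 3-hydroxy-4-[(2-methylbut-3-yn-2-yl)oxy]benzaldehyde
Conditions: DBU (1.05 equiv), CuCl2·2H2O (cat.), MeCN, 0 °C
Reagents that add atoms: none
Why: Copper-catalysed O-alkylation of a phenoxide by a tertiary propargylic chloride; one equivalent of amidine base ionises only the more acidic 4-hydroxyl (para to the formyl group), so mono-etherification at O4 is expected.

Step 2
Reactants: 3 3-hydroxy-4-[(2-methylbut-3-yn-2-yl)oxy]benzaldehyde
Product: 4 4-[(2-methylbut-3-yn-2-yl)oxy]-3-(triisopropylsilyloxy)benzaldehyde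
Conditions: TIPSCl, imidazole, DMF, rt
Reagents that add atoms: triisopropylsilyl chloride (TIPSCl), CC(C)[Si](Cl)(C(C)C)C(C)C
Why: Standard phenol silylation; the bulky aryl silyl ether should survive hot aprotic media, pH 11 hypochlorite and lithium enolates, and it leaves with the other silyl groups at the end.

Step 3
Reactants: 4 4-[(2-methylbut-3-yn-2-yl)oxy]-3-(triisopropylsilyloxy)benzaldehyde
Product: 6 2,2-dimethyl-8-(triisopropylsilyloxy)-2H-chromene-6-carbaldehyde, via allenylphenol 5 (not isolated)
Conditions: 1,2-dichlorobenzene, 180 °C
Reagents that add atoms: none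
Why: Aromatic propargyl Claisen rearrangement to the only free ortho position gives allenylphenol 5, which closes by 1,5-hydrogen shift and oxa-6π electrocyclisation to the 2,2-dimethylchromene; the other ortho position is blocked by the silyloxy group.

Step 4
Reactants: 6 2,2-dimethyl-8-(triisopropylsilyloxy)-2H-chromene-6-carbaldehyde
Product: 7 (3R,4R)-3,4-epoxy-2,2-dimethyl-8-(triisopropylsilyloxy)chromane-6-carbaldehyde
Conditions: (R,R)-(salen)MnCl (cat.; salen = N,N′-bis(3,5-di-tert-butylsalicylidene)cyclohexane-1,2-diamine dianion), aq. NaOCl (pH 11.3), 4-phenylpyridine N-oxide, CH2Cl2, 0 °C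
Reagents that add atoms: sodium hypochlorite, [Na+].[O-]Cl
Why: Jacobsen epoxidation of a cis, aryl-conjugated alkene in the 2,2-dimethylchromene class; the chiral diamine backbone selects the alkene face and sets C3′ and C4′ together as the (3R,4R)-oxirane.

Step 5
Reactants: 7 (3R,4R)-3,4-epoxy-2,2-dimethyl-8-(triisopropylsilyloxy)chromane-6-carbaldehyde
Product: 8 (3R,4S)-3,4-dihydroxy-2,2-dimethyl-8-(triisopropylsilyloxy)chromane-6-carbaldehyde
Conditions: HClO4 (cat.), THF/H2O, 0 °C to rt
Reagents that add atoms: water, O
Why: Acid-catalysed hydrolytic opening of the oxirane at benzylic C4′ with inversion gives the trans diol, while C3′ keeps its C–O bond; the formyl group para to O1′ disfavours a free benzylic cation, so a borderline SN2 course is expected.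

Step 6
Reactants: 8 (3R,4S)-3,4-dihydroxy-2,2-dimethyl-8-(triisopropylsilyloxy)chromane-6-carbaldehyde
Product: 9 (3R,4S)-3,4-bis(tert-butyldimethylsilyloxy)-2,2-dimethyl-8-(triisopropylsilyloxy)chromane-6-carbaldehyde (Ar–CHO)
Conditions: TBSOTf, 2,6-lutidine, CH2Cl2, 0 °C to rt
Reagents that add atoms: tert-butyldimethylsilyl trifluoromethanesulfonate (TBSOTf), CC(C)(C)[Si](C)(C)OS(=O)(=O)C(F)(F)F
Why: Silyl triflate with a hindered pyridine base silylates both secondary hydroxyls, including the neopentyl-type C3′–OH; the non-enolisable aryl aldehyde is left intact after aqueous work-up.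

Step 7
Reactants: 10 methyl acetoacetate
Product: 11 methyl (E)-3-methoxybut-2-enoate
Conditions: HC(OMe)3, H2SO4 (cat.), MeOH, rt
Reagents that add atoms: trimethyl orthoformate, COC(OC)OC
Why: Acid-catalysed conversion of a β-keto ester into its methyl enol ether through the dimethyl ketal; conjugation with the ester favours the E isomer.

Step 8
Reactants: 11 methyl (E)-3-methoxybut-2-enoate
Product: 13 1,3-dimethoxy-1-(trimethylsilyloxy)buta-1,3-diene (Brassard diene), via lithium dienolate 12 (not isolated)
Conditions: LDA, THF, −78 °C; TMSCl, −78 °C to rt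
Reagents that add atoms: chlorotrimethylsilane (TMSCl), C[Si](C)(C)Cl
Why: Kinetic γ-deprotonation of the β-methoxy enoate and O-silylation of dienolate 12 give the silyl ketene acetal diene, which is distilled and used at once; its ketene acetal geometry is of no consequence.

Step 9
Reactants: 9 (3R,4S)-3,4-bis(tert-butyldimethylsilyloxy)-2,2-dimethyl-8-(triisopropylsilyloxy)chromane-6-carbaldehyde (Ar–CHO); 13 1,3-dimethoxy-1-(trimethylsilyloxy)buta-1,3-diene
Product: 15 (6S)-6-Ar-4-methoxy-5,6-dihydro-2H-pyran-2-one, via silylated aldol adduct 14 (not isolated)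
Conditions: Ti(OiPr)4/(S)-BINOL (cat.), 4 Å MS, THF, −20 °C to rt; then TFA (cat.), CH2Cl2, 0 °C
Reagents that add atoms: none
Why: Catalytic asymmetric hetero-Diels–Alder reaction of a Brassard diene, which runs stepwise as a vinylogous Mukaiyama aldol (14) followed by acid-promoted lactonisation; the chiral titanium binaphtholate selects the aldehyde face and sets C2 as S, the remote ring D centres having no influence.

Step 10
Reactants: 15 (6S)-6-Ar-4-methoxy-5,6-dihydro-2H-pyran-2-one; 16 (E)-4-methoxybut-3-en-2-one
Product: 19 (2S)-2-Ar-6-[(E)-4-methoxy-2-oxobut-3-en-1-yl]-2,3-dihydro-4H-pyran-4-one, via lithium enolate 17 (not isolated), via lactol 18 (not isolated)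
Conditions: LiHMDS, THF, −78 °C (16, 2.5 equiv); add 15, −78 to −30 °C; then 1 M HCl, THF, 0 °C
Reagents that add atoms: water, O
Why: Claisen-type 1,2-addition of the kinetic lithium enolate 17 to the lactone carbonyl gives lactol 18, and dilute acid effects a Stork–Danheiser-type transposition (loss of the lactol hydroxyl, hydrolysis of the 4-methoxy enol ether) to the 2,3-dihydro-4H-pyran-4-one; O1 never leaves C8a, so C2 is untouched.

Step 11
Reactants: 19 (2S)-2-Ar-6-[(E)-4-methoxy-2-oxobut-3-en-1-yl]-2,3-dihydro-4H-pyran-4-one
Product: 22 (2S)-2-Ar-7-hydroxychroman-4-one, via Michael adduct 20 (not isolated), via dienone 21 (not isolated)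
Conditions: DBU (1.2 equiv), THF, 0 °C to rt; AcOH quench
Reagents that add atoms: none
Why: DBU removes a proton from C8, which lies between the C7 ketone and the vinylogous ester, and the resulting dienolate attacks through its α-carbon C4a the methoxy-bearing β-carbon C5 of the enone in a 6-endo-trig Michael addition that forms C4a–C5 and closes ring A (20). Methoxide then leaves C5 by E1cB to give dienone 21, and loss of the C4a proton with enolisation of the C7 ketone aromatises ring A to the phenol. The closest known reaction type is the cyclocondensation of 1,3-dicarbonyl dienolates with 3-alkoxy enones to phenols, run here inside one molecule in the manner of a polyketide aromatisation. The folding is fixed by ring size: attack through C8 would close a four-membered ring and attack through the C4 oxygen an eight-membered one, so hydrogen ends at C5 and hydroxyl at C7. No new stereocentre survives, since C4a and C5 are sp3 only in 20 and 21. The selectivity needed is C8 over C3 deprotonation; the doubly activated C8 methylene is far more acidic than C3, so an amidine base should leave C3 alone and O1 is not expelled from C2. The phenoxide of 22 also deactivates the C4 carbonyl by vinylogy until the acid quench. Loss of the aryl silyl ether to the liberated methanol would be harmless because step 12 removes it in any case.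

Step 12
Reactants: 22 (2S)-2-Ar-7-hydroxychroman-4-one
Product: 23 (2S)-7-hydroxy-2-[(3R,4S)-3,4,8-trihydroxy-2,2-dimethylchroman-6-yl]chroman-4-one (CNP0281318.3)
Conditions: HF·pyridine, pyridine, THF, 0 °C to rt
Reagents that add atoms: none
Why: Fluoride-driven cleavage of all three O–Si bonds in a buffered, weakly acidic medium; no C–O bond at a stereocentre is touched, and neither the base-labile ring C nor the acid-labile C4′ carbinol is stressed.

## Compound list

Ar = (3R,4S)-3,4-bis(tert-butyldimethylsilyloxy)-2,2-dimethyl-8-(triisopropylsilyloxy)chroman-6-yl.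

1 | 3,4-dihydroxybenzaldehyde | O=Cc1ccc(O)c(O)c1 | starting material
2 | 3-chloro-3-methylbut-1-yne | CC(C)(Cl)C#C | starting material
3 | 3-hydroxy-4-[(2-methylbut-3-yn-2-yl)oxy]benzaldehyde | O=Cc1ccc(OC(C)(C)C#C)c(O)c1 | intermediate
4 | 4-[(2-methylbut-3-yn-2-yl)oxy]-3-(triisopropylsilyloxy)benzaldehyde | O=Cc1ccc(OC(C)(C)C#C)c(O[Si](C(C)C)(C(C)C)C(C)C)c1 | intermediate
5 | 4-hydroxy-3-(3-methylbuta-1,2-dien-1-yl)-5-(triisopropylsilyloxy)benzaldehyde | O=Cc1cc(C=C=C(C)C)c(O)c(O[Si](C(C)C)(C(C)C)C(C)C)c1 | intermediate (not isolated)
6 | 2,2-dimethyl-8-(triisopropylsilyloxy)-2H-chromene-6-carbaldehyde | CC1(C)C=Cc2cc(C=O)cc(O[Si](C(C)C)(C(C)C)C(C)C)c2O1 | intermediate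
7 | (3R,4R)-3,4-epoxy-2,2-dimethyl-8-(triisopropylsilyloxy)chromane-6-carbaldehyde | CC1(C)Oc2c(O[Si](C(C)C)(C(C)C)C(C)C)cc(C=O)cc2[C@H]3O[C@@H]13 | intermediate
8 | (3R,4S)-3,4-dihydroxy-2,2-dimethyl-8-(triisopropylsilyloxy)chromane-6-carbaldehyde (trans diol) | CC1(C)Oc2c(O[Si](C(C)C)(C(C)C)C(C)C)cc(C=O)cc2[C@H](O)[C@H]1O | intermediate
9 | (3R,4S)-3,4-bis(tert-butyldimethylsilyloxy)-2,2-dimethyl-8-(triisopropylsilyloxy)chromane-6-carbaldehyde (Ar–CHO) | CC1(C)Oc2c(O[Si](C(C)C)(C(C)C)C(C)C)cc(C=O)cc2[C@H](O[Si](C)(C)C(C)(C)C)[C@H]1O[Si](C)(C)C(C)(C)C | intermediate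
10 | methyl acetoacetate | COC(=O)CC(C)=O | starting material
11 | methyl (E)-3-methoxybut-2-enoate | CO/C(C)=C/C(=O)OC | intermediate
12 | lithium 1,3-dimethoxybuta-1,3-dien-1-olate (dienolate of 11) | C=C(OC)C=C(OC)[O-].[Li+] | intermediate (not isolated)
13 | 1,3-dimethoxy-1-(trimethylsilyloxy)buta-1,3-diene (ketene acetal geometry not controlled) | C=C(OC)C=C(OC)O[Si](C)(C)C | intermediate
14 | methyl (2E,5S)-5-Ar-3-methoxy-5-(trimethylsilyloxy)pent-2-enoate | CC1(C)Oc2c(O[Si](C(C)C)(C(C)C)C(C)C)cc([C@@H](O[Si](C)(C)C)C/C(OC)=C\C(=O)OC)cc2[C@H](O[Si](C)(C)C(C)(C)C)[C@H]1O[Si](C)(C)C(C)(C)C | intermediate (not isolated)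
15 | (6S)-6-Ar-4-methoxy-5,6-dihydro-2H-pyran-2-one | CC1(C)Oc2c(O[Si](C(C)C)(C(C)C)C(C)C)cc([C@@H]3CC(OC)=CC(=O)O3)cc2[C@H](O[Si](C)(C)C(C)(C)C)[C@H]1O[Si](C)(C)C(C)(C)C | intermediate
16 | (E)-4-methoxybut-3-en-2-one | CO/C=C/C(C)=O | starting material
17 | lithium (E)-4-methoxybuta-1,3-dien-2-olate (kinetic enolate of 16) | [Li+].[O-]C(=C)/C=C/OC | intermediate (not isolated)
18 | (6S)-6-Ar-2-hydroxy-4-methoxy-2-[(E)-4-methoxy-2-oxobut-3-en-1-yl]-5,6-dihydro-2H-pyran (lactol, both configurations at the lactol carbon) | CC1(C)Oc2c(O[Si](C(C)C)(C(C)C)C(C)C)cc([C@@H]3CC(OC)=CC(O)(CC(=O)/C=C/OC)O3)cc2[C@H](O[Si](C)(C)C(C)(C)C)[C@H]1O[Si](C)(C)C(C)(C)C | intermediate (not isolated)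
19 | (2S)-2-Ar-6-[(E)-4-methoxy-2-oxobut-3-en-1-yl]-2,3-dihydro-4H-pyran-4-one | CC1(C)Oc2c(O[Si](C(C)C)(C(C)C)C(C)C)cc([C@@H]3CC(=O)C=C(CC(=O)/C=C/OC)O3)cc2[C@H](O[Si](C)(C)C(C)(C)C)[C@H]1O[Si](C)(C)C(C)(C)C | intermediate
20 | (2S)-2-Ar-5-methoxy-2,3,5,6-tetrahydro-4H-chromene-4,7(4aH)-dione (C4a and C5 transient, not defined) | CC1(C)Oc2c(O[Si](C(C)C)(C(C)C)C(C)C)cc([C@@H]3CC(=O)C4C(OC)CC(=O)C=C4O3)cc2[C@H](O[Si](C)(C)C(C)(C)C)[C@H]1O[Si](C)(C)C(C)(C)C | intermediate (not isolated)
21 | (2S)-2-Ar-2,3-dihydro-4H-chromene-4,7(4aH)-dione (C4a transient, not defined) | CC1(C)Oc2c(O[Si](C(C)C)(C(C)C)C(C)C)cc([C@@H]3CC(=O)C4C=CC(=O)C=C4O3)cc2[C@H](O[Si](C)(C)C(C)(C)C)[C@H]1O[Si](C)(C)C(C)(C)C | intermediate (not isolated)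
22 | (2S)-2-Ar-7-hydroxychroman-4-one | CC1(C)Oc2c(O[Si](C(C)C)(C(C)C)C(C)C)cc([C@@H]3CC(=O)c4ccc(O)cc4O3)cc2[C@H](O[Si](C)(C)C(C)(C)C)[C@H]1O[Si](C)(C)C(C)(C)C | intermediate
23 | (2S)-7-hydroxy-2-[(3R,4S)-3,4,8-trihydroxy-2,2-dimethylchroman-6-yl]chroman-4-one | CC1(C)Oc2c(O)cc([C@@H]3CC(=O)c4ccc(O)cc4O3)cc2[C@H](O)[C@H]1O | target

## Step count and risks

Total step count: 12. Longest linear sequence: 10 (steps 1–6 and 9–12); steps 7 and 8 form a two-step branch that joins at step 9.

**Step 11 (key step).** What may go wrong: deprotonation at C3 in competition with C8, followed by β-elimination of O1, which opens ring C and loses the C2 configuration. Slow folding of the chain into the cisoid geometry needed for 6-endo attack could also let intermolecular Michael addition take over. Fallback: the classical flavanone assembly, setting out from aldehyde 9. 2′,4′-Dihydroxyacetophenone is converted with MOMCl and K2CO3 into 1-[2-hydroxy-4-(methoxymethoxy)phenyl]ethanone F1. Claisen–Schmidt condensation of F1 with 9 in ethanolic KOH, which is expected to remove the aryl silyl ether as well, gives the (E)-chalcone F2. Oxa-Michael closure with NaOAc in refluxing ethanol gives the flavanone as C2 epimers. The (2S)-7-O-methoxymethyl flavanone F3 is separated, and the unwanted epimer is returned to the equilibration. Brief methanolic HCl at 0 °C to room temperature removes the acetal and the two silyl ethers, and the route is rejoined at target 23. This path gives up catalyst control of C2, which is what the key step is meant to provide.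

**Step 10.** What may go wrong: slow 1,2-addition to the deactivated vinylogous carbonate carbonyl while the enolate condenses with itself. γ-Deprotonation of 15 with β-elimination of O1 is a second risk. In the acid stage, ring–chain opening of the lactol followed by O-cyclisation onto C5 would give a 4-pyranone. Fallback: setting out from lactone 15, a vinylogous amide replaces the vinylogous ester. The lithium enolate of commercial (E)-4-(dimethylamino)but-3-en-2-one is not a Michael acceptor and tolerates warming. It is added to 15, and the same acid work-up gives the enaminone (2S)-2-Ar-6-[(E)-4-(dimethylamino)-2-oxobut-3-en-1-yl]-2,3-dihydro-4H-pyran-4-one F4. In warm acetic acid F4 should close through C4a onto C5 with loss of dimethylamine and aromatise, rejoining the route at 22.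

**Step 9.** What may go wrong: low turnover with an electron-rich, bulky aryl aldehyde; erosion of facial selectivity by an uncatalysed background addition; partial loss of the benzylic silyl ether during acid lactonisation. Fallback: setting out from aldehyde 9 and methyl acetoacetate 10. Compound 10 is converted by two silylations into 1-methoxy-1,3-bis(trimethylsilyloxy)buta-1,3-diene F5. A Ti(OiPr)4/(S)-BINOL-catalysed vinylogous Mukaiyama aldol reaction with 9 and mild acidic desilylation give methyl (5S)-5-Ar-5-hydroxy-3-oxopentanoate F6. Brief K2CO3 in methanol lactonises F6 to (6S)-6-Ar-4-hydroxy-5,6-dihydro-2H-pyran-2-one F7, and O-methylation with Me2SO4 and K2CO3 in acetone rejoins the route at 15.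

**Step 4.** What may go wrong: oxidation of the formyl group by hypochlorite or by the oxo-manganese species, and incomplete enantioselection. Fallback: setting out from chromene 6, the aldehyde is masked with HC(OMe)3 and catalytic acid as 6-(dimethoxymethyl)-2,2-dimethyl-8-(triisopropylsilyloxy)-2H-chromene F8. The same epoxidation then gives (3R,4R)-6-(dimethoxymethyl)-3,4-epoxy-2,2-dimethyl-8-(triisopropylsilyloxy)chromane F9. The aqueous acid of step 5 opens the oxirane and hydrolyses the acetal in one operation, rejoining the route at diol 8.

**Step 12.** What may go wrong: slow cleavage of the hindered C3′ silyl ether, so that long exposure gives partly desilylated mixtures and begins to stress the C4′ carbinol. Fallback: setting out from 22, the work is split between two mechanisms. Acetic acid-buffered Bu4NF removes the aryl silyl ether first to give (2S)-2-[(3R,4S)-3,4-bis(tert-butyldimethylsilyloxy)-8-hydroxy-2,2-dimethylchroman-6-yl]-7-hydroxychroman-4-one F10. Acid-catalysed methanolysis (dilute HCl in methanol, 0 °C) then cleaves the two alkyl silyl ethers, rejoining the route at target 23.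

## Further compounds

F1 | step 11 | 1-[2-hydroxy-4-(methoxymethoxy)phenyl]ethanone | CC(=O)c1ccc(OCOC)cc1O
F2 | step 11 | (E)-3-[(3R,4S)-3,4-bis(tert-butyldimethylsilyloxy)-8-hydroxy-2,2-dimethylchroman-6-yl]-1-[2-hydroxy-4-(methoxymethoxy)phenyl]prop-2-en-1-one | CC1(C)Oc2c(O)cc(/C=C/C(=O)c3ccc(OCOC)cc3O)cc2[C@H](O[Si](C)(C)C(C)(C)C)[C@H]1O[Si](C)(C)C(C)(C)C
F3 | step 11 | (2S)-2-[(3R,4S)-3,4-bis(tert-butyldimethylsilyloxy)-8-hydroxy-2,2-dimethylchroman-6-yl]-7-(methoxymethoxy)chroman-4-one | CC1(C)Oc2c(O)cc([C@@H]3CC(=O)c4ccc(OCOC)cc4O3)cc2[C@H](O[Si](C)(C)C(C)(C)C)[C@H]1O[Si](C)(C)C(C)(C)C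
F4 | step 10 | (2S)-2-[(3R,4S)-3,4-bis(tert-butyldimethylsilyloxy)-2,2-dimethyl-8-(triisopropylsilyloxy)chroman-6-yl]-6-[(E)-4-(dimethylamino)-2-oxobut-3-en-1-yl]-2,3-dihydro-4H-pyran-4-one | CC1(C)Oc2c(O[Si](C(C)C)(C(C)C)C(C)C)cc([C@@H]3CC(=O)C=C(CC(=O)/C=C/N(C)C)O3)cc2[C@H](O[Si](C)(C)C(C)(C)C)[C@H]1O[Si](C)(C)C(C)(C)C
F5 | step 9 | 1-methoxy-1,3-bis(trimethylsilyloxy)buta-1,3-diene | C=C(O[Si](C)(C)C)C=C(OC)O[Si](C)(C)C
F6 | step 9 | methyl (5S)-5-[(3R,4S)-3,4-bis(tert-butyldimethylsilyloxy)-2,2-dimethyl-8-(triisopropylsilyloxy)chroman-6-yl]-5-hydroxy-3-oxopentanoate | CC1(C)Oc2c(O[Si](C(C)C)(C(C)C)C(C)C)cc([C@@H](O)CC(=O)CC(=O)OC)cc2[C@H](O[Si](C)(C)C(C)(C)C)[C@H]1O[Si](C)(C)C(C)(C)C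
F7 | step 9 | (6S)-6-[(3R,4S)-3,4-bis(tert-butyldimethylsilyloxy)-2,2-dimethyl-8-(triisopropylsilyloxy)chroman-6-yl]-4-hydroxy-5,6-dihydro-2H-pyran-2-one | CC1(C)Oc2c(O[Si](C(C)C)(C(C)C)C(C)C)cc([C@@H]3CC(O)=CC(=O)O3)cc2[C@H](O[Si](C)(C)C(C)(C)C)[C@H]1O[Si](C)(C)C(C)(C)C
F8 | step 4 | 6-(dimethoxymethyl)-2,2-dimethyl-8-(triisopropylsilyloxy)-2H-chromene | COC(OC)c1cc(O[Si](C(C)C)(C(C)C)C(C)C)c2OC(C)(C)C=Cc2c1
F9 | step 4 | (3R,4R)-6-(dimethoxymethyl)-3,4-epoxy-2,2-dimethyl-8-(triisopropylsilyloxy)chromane | CC1(C)Oc2c(O[Si](C(C)C)(C(C)C)C(C)C)cc(C(OC)OC)cc2[C@H]3O[C@@H]13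
F10 | step 12 | (2S)-2-[(3R,4S)-3,4-bis(tert-butyldimethylsilyloxy)-8-hydroxy-2,2-dimethylchroman-6-yl]-7-hydroxychroman-4-one | CC1(C)Oc2c(O)cc([C@@H]3CC(=O)c4ccc(O)cc4O3)cc2[C@H](O[Si](C)(C)C(C)(C)C)[C@H]1O[Si](C)(C)C(C)(C)C
A1 | alternative 1 | (3R,4S)-6-bromo-4-(tert-butyldimethylsilyloxy)-8-(methoxymethoxy)-2,2-dimethylchroman-3-ol | CC1(C)Oc2c(OCOC)cc(Br)cc2[C@H](O[Si](C)(C)C(C)(C)C)[C@H]1O
A2 | alternative 1 | 4-bromo-2-{(S)-(tert-butyldimethylsilyloxy)[(2R)-3,3-dimethyloxiran-2-yl]methyl}-6-(methoxymethoxy)phenol | Oc1c(OCOC)cc(Br)cc1[C@H](O[Si](C)(C)C(C)(C)C)[C@H]1OC1(C)C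
A3 | alternative 2 | (2S,4S)-7-(methoxymethoxy)-2-[8-(methoxymethoxy)-2,2-dimethyl-2H-chromen-6-yl]chroman-4-ol | CC1(C)Oc2c(OCOC)cc([C@@H]3C[C@H](O)c4ccc(OCOC)cc4O3)cc2C=C1
A4 | alternative 2 | (1S,3S)-1-[2-bromo-4-(methoxymethoxy)phenyl]-3-[8-(methoxymethoxy)-2,2-dimethyl-2H-chromen-6-yl]propane-1,3-diol | CC1(C)Oc2c(OCOC)cc([C@@H](O)C[C@H](O)c3ccc(OCOC)cc3Br)cc2C=C1
A5 | alternative 3 | (3S)-6-bromo-3-hydroxy-8-(methoxymethoxy)-2,2-dimethylchroman-4-one | CC1(C)Oc2c(OCOC)cc(Br)cc2C(=O)[C@H]1O
A6 | alternative 3 | 5-bromo-3-(methoxymethoxy)-2-[(2-methyl-1-oxopropan-2-yl)oxy]benzaldehyde | CC(C)(C=O)Oc1c(OCOC)cc(Br)cc1C=O
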